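In amounts, this flask is a balance of solid L: of a charge c, a molar loss Q has left by a given time, so the fraction still solid is 1 − Q/c. Two amounts stand in that fraction, c and Q.

all flasks: E 1.95 M

| flask | L | remark | time |
|---|---|---|---|
| amber | 1 M | run made earlier |  |
| violet | 2.2 M | run made earlier |  |
| flask | 1.5 M |  | 50 h |

| run | time / h | L / % | G / % | D / % |
|---|---|---|---|---|
| amber | 2.00 | 89.7 | 1.4 | 0.1 |
| amber | 6.00 | 80.5 | 3.7 | 1.0 |
| amber | 12.0 | 70.9 | 6.0 | 4.0 |
| amber | 15.0 | 66.7 | 8.2 | 6.2 |
| amber | 25.0 | 53.5 | 10.5 | 13.1 |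
| amber | 30.0 | 47.7 | 11.2 | 15.1 |
| amber | 40.0 | 37.2 | 14.5 | 17.3 |
| violet | 6.00 | 90.8 | 1.4 | 0.3 |
| violet | 12.0 | 87.0 | 3.7 | 2.3 |
| violet | 15.0 | 84.6 | 3.6 | 2.8 |
| violet | 25.0 | 79.3 | 4.8 | 6.4 |
| violet | 30.0 | 76.5 | 5.8 | 7.2 |
| violet | 40.0 | 70.2 | 6.5 | 7.6 |

(each reading ± 0.5 percentage points)

- L is a solid; its amount is given per volume of the solution
- the earlier runs were read with a standard deviation of 0.5 percentage points
- on the list of suspects stand: Z + E -> G; E + G <-> D; L <-> Z; E + G -> X
- at the start none of L is in solution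

- how much L there is at 50 h, in percent of the L charged (only what is still solid)
- how much G there is at 50 h, in percent of the L charged
- how much D there is at 50 h, in percent of the L charged

By 40.0 h, amber has lost 0.628 M and violet 0.656 M, although violet's charge is 2.20 times amber's. The loss reads as zero order in the solid. I take the mean, 0.642 M, and extend it at the mean drain read from 12.0 h to 40.0 h, 0.0126 M h⁻¹. This gives the common molar loss Q at 50 h, 0.768 M, which leaves 48.8% of this flask's L solid.

The forecast gives 51.3% L, 10.5% G and 12.5% D, holding that “The flask should follow the same molar curves”. Its L stands 2.5 percentage points above mine, since its drain falls with the reagent E and mine stays straight.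

The flask gives 51.5% L, 10.7% G and 13.5% D.

    Z + E → G (k = 0.0500 M⁻¹ h⁻¹)
    E + G ⇌ D (K = 1.50 M⁻¹, k = 0.0690 M⁻¹ h⁻¹)
    L ⇌ Z, rate k3*(cs3 - [Z]) while solid is left; crystals form when [Z] > cs3 (solubility = 0.200 M, k = 0.320 h⁻¹)
    E + G → X (k = 0.0290 M⁻¹ h⁻¹)

This flask has lost 0.727 M, less than my Q of 0.768 M. At 17.1 h, in this flask, the dissolved form Z is made 1.04 times as fast as it is used, each step taken net, a quasi-steady state in which solid leaves about as fast as Z passes on. The forecast would fail if a run showed Q changing with c: charges of 1.36 M and 1.67 M move the L answer by 5 points, to the 46.5% and 56.5% that this flask's molar loss, held fixed, gives at those charges. For this flask read at 30 h, Q taken as the runs' mean loss at that time, 0.520 M, leaves 65.3% solid, and the flask holds 65.1%.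

The numbers in the tables come from a simulation with constants of no real substance.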